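The readings come from a simulation with made-up constants; noise was put on by code.

If two products of one charge change places, I look for the moment at which they do it.

common to all: Z 0.50 M
- delta: the very flask that is asked about, followed so far
- flask: time 20 h

delta run (percent of the Z charged)

| time / h | X / % | E / % |
|---|---|---|
| 0.667 | 1.7 | 3.2 |
| 2.00 | 4.5 | 6.2 |
| 4.00 | 11.9 | 7.9 |
| 5.00 | 13.1 | 8.4 |
| 8.00 | 20.4 | 7.5 |
| 10.0 | 23.5 | 8.7 |

(scatter of a reading: 0.5 percentage points)



- ratio of X to E at 12 min
- ratio of X to E at 2.0 h
- ratio of X to E at 20 h

The delta run looks contradictory at first. E gains 3.2% in the first 0.667 h, but 0.8 percentage points between 4.00 h and 10.0 h, and over those same hours X gains 12 points. So X does not follow E's feed. I take it that X draws on a store filled earlier, which gives X an induction period. In the delta run E leads at 2.00 h and X leads at 4.00 h, so I draw a straight line between those readings: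

crossing = 2.00 h + 2.00 h × 1.7 points / (1.7 points + 4 points) = 2.60 h

This crossing time, at which the delta readings, with their scatter, show as much X as E, is my yardstick. Since 2.0 h lies before it, I keep the reading's ratio there, 0.726. If X comes second-hand, the early ratio shrinks in proportion to time, so I scale the first reading back:

ratio at 12 min = 0.531 × 0.2 h / 0.667 h = 0.159

Far past the crossing, at 20 h, I expect more than the 2.70 read at 10.0 h.

The forecast says 0.4, 0.77 and 6, holding that "X seems present from the start", so its early ratio is higher than mine.

The flask gives 0.0705, 0.802 and 3.69.

    Z ⇌ Q (K = 2.60, k = 0.00170 /min)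
    Z → E (k = 0.00160 /min)
    D → X (k = 0.00220 /min)
    Z ⇌ D (K = 14.0, k = 0.00810 /min)
    2 Z → G (k = 0.0270 /M/min)

In the flask, half of the turnover of the step from Z to D up to 20 h is done by 0.638 h, whereas the step from D to X has 74% of its turnover behind it after 10.0 h; at 2.00 h, before my crossing of 2.60 h, the flask holds D 24.7% against X 4.89%, and X draws level with E at 2.49 h. The neighbour charged with 2.0 M of Z stands at 0.873 at 2.0 h, under one and so on the same side of its crossing as the flask, and it reaches 3.70 at 20 h.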